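**Plan**

1. Cuts: the caffeate C–O bond; the cyclohexene bonds C2=C3 (ring-closing metathesis) and C1–C2 (isopropenyl Grignard); then the C5–C1' bond between the two quaternary carbons.
2. Enabling feature: with C1 at the aldehyde level, O=C1–C6–C5–C1'–C2'=CH2 (ring carbons C1, C6, C5; cyclopentane C1', C2' and its exocyclic methylene carbon) is a δ,ε-unsaturated carbonyl array, the retron of an anionic oxy-Cope shift. In the precursor 14 the methylene carbon is temporarily bonded to the future C1.
3. Forward order: the cyclopentene ring is bought (1) and carried to amide 8; vinyl iodide 11 is joined to give the acyclic dienol 14; the [3,3] shift forms C5–C1' and the exocyclic methylene; the cyclohexene ring is closed afterwards; the ester is made last.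
4. Stereochemistry: the S carbinol of 14 (CBS reduction) is transferred to both quaternary centres through a chair transition state with fixed alkene geometries (E from syn-carboalumination, ring-fixed cyclopentene). C1 comes from a second, reagent-controlled CBS reduction; the E cinnamate comes with caffeic acid.

Key step: step 7

Remark: ring numbering is C1 (carbinol carbon) to C6 with C5 quaternary, and C1' (quaternary), C2' (=CH2) in the cyclopentane. The catechol is assumed to need protection and is carried as its bis-TBS ether. Both CBS reductions are assumed to follow the usual model with the alkenyl group as the large substituent.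

**Route**

Step 1
Reactants: 1 2-methylcyclopent-2-en-1-one
Product: 3 2-methylcyclopent-1-en-1-yl trifluoromethanesulfonate, via lithium 2-methylcyclopent-1-en-1-olate 2 (not isolated)
Conditions: L-Selectride, THF, −78 °C; then PhNTf2, −78 °C → rt
Reagents that add atoms: N-phenylbis(trifluoromethanesulfonimide), O=S(=O)(N(c1ccccc1)S(=O)(=O)C(F)(F)F)C(F)(F)F
Why: Conjugate reduction of the β-unsubstituted enone gives the regiodefined tetrasubstituted enolate, and its O-sulfonylation (conjugate reduction–enolate trapping) should fix the ring alkene between C1 and the methyl-bearing C2.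

Step 2
Reactants: 3 2-methylcyclopent-1-en-1-yl trifluoromethanesulfonate; 4 ethyl bromoacetate
Product: 6 ethyl 2-(2-methylcyclopent-1-en-1-yl)acetate, via Reformatsky reagent 5 (not isolated)
Conditions: 4, Zn dust, THF, rt; then 3, Pd(PPh3)4 (5 mol %), THF/DMPU, 60 °C
Reagents that add atoms: none
Why: Oxidative addition of Pd(0) into the alkenyl C–OTf bond, transmetalation of the zinc ester enolate and reductive elimination (Negishi-type coupling of a Reformatsky reagent) should attach the acetate carbon without moving the alkene.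

Step 3
Reactants: 6 ethyl 2-(2-methylcyclopent-1-en-1-yl)acetate; 7 N,O-dimethylhydroxylamine hydrochloride
Product: 8 N-methoxy-N-methyl-2-(2-methylcyclopent-1-en-1-yl)acetamide
Conditions: i-PrMgCl (3 equiv), THF, −20 °C → 0 °C
Reagents that add atoms: none
Why: The chloromagnesium amide of 7 should add to the ester faster than the ester is enolized, and the chelated adduct collapses only on work-up (Weinreb amide formation from an ester).

Step 4
Reactants: 9 pent-1-en-4-yne
Product: 11 (1E)-1-iodo-2-methylpenta-1,4-diene, via alkenylalane 10 (not isolated)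
Conditions: Me3Al (2 equiv), Cp2ZrCl2 (0.25 equiv), CH2Cl2, 0 °C → rt; then I2, THF, −30 °C → 0 °C
Reagents that add atoms: trimethylaluminium, C[Al](C)C; iodine, II
Why: Zr-catalysed syn-carboalumination (Negishi carboalumination) puts methyl on the internal and aluminium on the terminal alkyne carbon, and iodinolysis with retention should give the E iodide while the isolated alkene stays untouched.

Step 5
Reactants: 11 (1E)-1-iodo-2-methylpenta-1,4-diene; 8 N-methoxy-N-methyl-2-(2-methylcyclopent-1-en-1-yl)acetamide
Product: 13 (3E)-4-methyl-1-(2-methylcyclopent-1-en-1-yl)hepta-3,6-dien-2-one, via alkenyllithium 12 (not isolated)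
Conditions: 11, t-BuLi (2 equiv), Et2O, −78 °C; then 8, −78 °C → −40 °C; aq NH4Cl
Reagents that add atoms: none
Why: Iodine–lithium exchange proceeds with retention of alkene geometry, and the N-methoxy chelate of the adduct prevents over-addition (Weinreb ketone synthesis), so the E enone should result.

Step 6
Reactants: 13 (3E)-4-methyl-1-(2-methylcyclopent-1-en-1-yl)hepta-3,6-dien-2-one
Product: 14 (2S,3E)-4-methyl-1-(2-methylcyclopent-1-en-1-yl)hepta-3,6-dien-2-ol
Conditions: (R)-Me-CBS (0.5 equiv), catecholborane, toluene, −78 °C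
Reagents that add atoms: none
Why: In the CBS reduction the ketone binds with its alkenyl (large) group away from the catalyst and hydride is delivered to one face only, which should set C2 as S; catecholborane at −78 °C leaves the alkenes alone.

Step 7
Reactants: 14 (2S,3E)-4-methyl-1-(2-methylcyclopent-1-en-1-yl)hepta-3,6-dien-2-ol
Product: 17 (3S)-3-methyl-3-[(1S)-1-methyl-2-methylidenecyclopentyl]hex-5-enal, via potassium alkoxide 15 (not isolated), via potassium enolate 16 (not isolated)
Conditions: KH (2 equiv), 18-crown-6 (2 equiv), THF, 0 °C → rt; AcOH, THF, −78 °C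
Reagents that add atoms: none
Why: KH forms alkoxide 15, and a concerted anionic oxy-Cope [3,3] shift through a six-membered chair array (ring C2', ring C1', chain C1, C2, C3, C4 of 14) breaks C1–C2, forms the bond from C4 to ring carbon C2' and leaves enolate 16 and the exocyclic methylene. The closest known reaction type is the anionic oxy-Cope rearrangement of acyclic 1,5-dien-3-olates. No ring is closed; the only cyclic array is the transition state. Both quaternary centres arise here: the S carbinol carbon places O⁻ equatorial (axial O⁻ would be 1,3-diaxial to the C4 methyl), the E alkene puts that methyl axial and the allyl arm equatorial, and the ring-fixed tetrasubstituted cyclopentene alkene fixes which face bonds, so the chair should give the (3S,1'S) pair. The step needs the concerted shift to outrun fragmentation of the alkoxide and the chair to beat the boat; the acyclic diene reaches an unstrained chair, whereas the boat would eclipse both fully substituted termini.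

Step 8
Reactants: 17 (3S)-3-methyl-3-[(1S)-1-methyl-2-methylidenecyclopentyl]hex-5-enal; 18 isopropenylmagnesium bromide
Product: 19 (3RS,5S)-2,5-dimethyl-5-[(1S)-1-methyl-2-methylidenecyclopentyl]octa-1,7-dien-3-ol
Conditions: THF, −78 °C → 0 °C; aq NH4Cl
Reagents that add atoms: none
Why: Grignard 1,2-addition to the aldehyde brings in the last two ring carbons; the new carbinol centre is not controlled here and is expected as a mixture that converges in step 10.

Step 9
Reactants: 19 (3RS,5S)-2,5-dimethyl-5-[(1S)-1-methyl-2-methylidenecyclopentyl]octa-1,7-dien-3-ol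
Product: 20 (1RS,5S)-2,5-dimethyl-5-[(1S)-1-methyl-2-methylidenecyclopentyl]cyclohex-2-en-1-ol
Conditions: Grubbs second-generation catalyst (5 mol %), CH2Cl2 (5 mM), 40 °C
Reagents that add atoms: none
Why: Ring-closing metathesis between the allyl and isopropenyl groups should close the six-membered ring with the trisubstituted C2=C3 alkene, helped by the quaternary C5, while the hindered exocyclic methylene next to C1' stays out.

Step 10
Reactants: 20 (1RS,5S)-2,5-dimethyl-5-[(1S)-1-methyl-2-methylidenecyclopentyl]cyclohex-2-en-1-ol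
Product: 21 (5S)-2,5-dimethyl-5-[(1S)-1-methyl-2-methylidenecyclopentyl]cyclohex-2-en-1-one
Conditions: Dess–Martin periodinane, CH2Cl2, 0 °C → rt
Reagents that add atoms: none
Why: Dess–Martin oxidation of the allylic alcohol should merge both C1 epimers into one enone without touching the alkenes or the quaternary centres.

Step 11
Reactants: 21 (5S)-2,5-dimethyl-5-[(1S)-1-methyl-2-methylidenecyclopentyl]cyclohex-2-en-1-one
Product: 22 (1S,5S)-2,5-dimethyl-5-[(1S)-1-methyl-2-methylidenecyclopentyl]cyclohex-2-en-1-ol
Conditions: (R)-Me-CBS (1 equiv), catecholborane, toluene, −78 °C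
Reagents that add atoms: none
Why: CBS reduction with the C2=C3 side as the large group should deliver hydride under reagent control to give the 1S alcohol, with oxygen trans to the C5 methyl as in the target.

Step 12
Reactants: 23 caffeic acid
Product: 25 (2E)-3-[3,4-bis(tert-butyldimethylsilyloxy)phenyl]prop-2-enoic acid, via tris-silylated caffeate 24 (not isolated)
Conditions: TBSCl (3.3 equiv), imidazole, DMF, rt; then AcOH/THF/H2O, rt
Reagents that add atoms: tert-butyldimethylsilyl chloride, CC(C)(C)[Si](C)(C)Cl
Why: Exhaustive silylation followed by mild aqueous acid should cleave only the labile silyl ester and leave the two aryl silyl ethers.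

Step 13
Reactants: 22 (1S,5S)-2,5-dimethyl-5-[(1S)-1-methyl-2-methylidenecyclopentyl]cyclohex-2-en-1-ol; 25 (2E)-3-[3,4-bis(tert-butyldimethylsilyloxy)phenyl]prop-2-enoic acid
Product: 26 (1S,5S)-2,5-dimethyl-5-[(1S)-1-methyl-2-methylidenecyclopentyl]cyclohex-2-en-1-yl (2E)-3-[3,4-bis(tert-butyldimethylsilyloxy)phenyl]prop-2-enoate
Conditions: DCC, DMAP (cat.), CH2Cl2, 0 °C → rt
Reagents that add atoms: none
Why: Steglich esterification acylates the alcohol oxygen, so the C1 configuration is retained and the allylic C–O bond is never ionized.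

Step 14
Reactants: 26 (1S,5S)-2,5-dimethyl-5-[(1S)-1-methyl-2-methylidenecyclopentyl]cyclohex-2-en-1-yl (2E)-3-[3,4-bis(tert-butyldimethylsilyloxy)phenyl]prop-2-enoate
Product: 27 (1S,5S)-2,5-dimethyl-5-[(1S)-1-methyl-2-methylidenecyclopentyl]cyclohex-2-en-1-yl (2E)-3-(3,4-dihydroxyphenyl)prop-2-enoate
Conditions: HF·pyridine, pyridine/THF, 0 °C → rt, argon
Reagents that add atoms: none
Why: Buffered fluoride should cleave the two aryl silyl ethers while the allylic ester, the alkenes and the stereocentres are left intact.

**Compound list**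

1 | 2-methylcyclopent-2-en-1-one | CC1=CCCC1=O | starting material
2 | lithium 2-methylcyclopent-1-en-1-olate | CC1=C([O-])CCC1.[Li+] | intermediate
3 | 2-methylcyclopent-1-en-1-yl trifluoromethanesulfonate | CC1=C(OS(=O)(=O)C(F)(F)F)CCC1 | intermediate
4 | ethyl bromoacetate | CCOC(=O)CBr | starting material
5 | (2-ethoxy-2-oxoethyl)zinc bromide | CCOC(=O)C[Zn]Br | intermediate
6 | ethyl 2-(2-methylcyclopent-1-en-1-yl)acetate | CCOC(=O)CC1=C(C)CCC1 | intermediate
7 | N,O-dimethylhydroxylamine hydrochloride | CNOC.Cl | starting material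
8 | N-methoxy-N-methyl-2-(2-methylcyclopent-1-en-1-yl)acetamide | CON(C)C(=O)CC1=C(C)CCC1 | intermediate
9 | pent-1-en-4-yne | C=CCC#C | starting material
10 | dimethyl[(1E)-2-methylpenta-1,4-dien-1-yl]alumane | C=CC/C(C)=C/[Al](C)C | intermediate
11 | (1E)-1-iodo-2-methylpenta-1,4-diene | C=CC/C(C)=C/I | intermediate
12 | [(1E)-2-methylpenta-1,4-dien-1-yl]lithium | C=CC/C(C)=C/[Li] | intermediate
13 | (3E)-4-methyl-1-(2-methylcyclopent-1-en-1-yl)hepta-3,6-dien-2-one | CC1=C(CC(=O)/C=C(\C)CC=C)CCC1 | intermediate
14 | (2S,3E)-4-methyl-1-(2-methylcyclopent-1-en-1-yl)hepta-3,6-dien-2-ol | CC1=C(C[C@H](O)/C=C(\C)CC=C)CCC1 | intermediate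
15 | potassium (2S,3E)-4-methyl-1-(2-methylcyclopent-1-en-1-yl)hepta-3,6-dien-2-olate | CC1=C(C[C@H]([O-])/C=C(\C)CC=C)CCC1.[K+] | intermediate
16 | potassium (1E,3S)-3-methyl-3-[(1S)-1-methyl-2-methylidenecyclopentyl]hexa-1,5-dien-1-olate | C=C1CCC[C@]1(C)[C@@](C)(CC=C)/C=C/[O-].[K+] | intermediate
17 | (3S)-3-methyl-3-[(1S)-1-methyl-2-methylidenecyclopentyl]hex-5-enal | C=C1CCC[C@]1(C)[C@@](C)(CC=C)CC=O | intermediate
18 | isopropenylmagnesium bromide | C=C(C)[Mg]Br | starting material
19 | (3RS,5S)-2,5-dimethyl-5-[(1S)-1-methyl-2-methylidenecyclopentyl]octa-1,7-dien-3-ol | C=C1CCC[C@]1(C)[C@@](C)(CC=C)CC(O)C(C)=C | intermediate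
20 | (1RS,5S)-2,5-dimethyl-5-[(1S)-1-methyl-2-methylidenecyclopentyl]cyclohex-2-en-1-ol | C=C1CCC[C@]1(C)[C@@]1(C)CC=C(C)C(O)C1 | intermediate
21 | (5S)-2,5-dimethyl-5-[(1S)-1-methyl-2-methylidenecyclopentyl]cyclohex-2-en-1-one | C=C1CCC[C@]1(C)[C@@]1(C)CC=C(C)C(=O)C1 | intermediate
22 | (1S,5S)-2,5-dimethyl-5-[(1S)-1-methyl-2-methylidenecyclopentyl]cyclohex-2-en-1-ol | C=C1CCC[C@]1(C)[C@@]1(C)CC=C(C)[C@@H](O)C1 | intermediate
23 | caffeic acid | OC(=O)/C=C/c1ccc(O)c(O)c1 | starting material
24 | tert-butyldimethylsilyl (2E)-3-[3,4-bis(tert-butyldimethylsilyloxy)phenyl]prop-2-enoate | CC(C)(C)[Si](C)(C)OC(=O)/C=C/c1ccc(O[Si](C)(C)C(C)(C)C)c(O[Si](C)(C)C(C)(C)C)c1 | intermediate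
25 | (2E)-3-[3,4-bis(tert-butyldimethylsilyloxy)phenyl]prop-2-enoic acid | OC(=O)/C=C/c1ccc(O[Si](C)(C)C(C)(C)C)c(O[Si](C)(C)C(C)(C)C)c1 | intermediate
26 | (1S,5S)-2,5-dimethyl-5-[(1S)-1-methyl-2-methylidenecyclopentyl]cyclohex-2-en-1-yl (2E)-3-[3,4-bis(tert-butyldimethylsilyloxy)phenyl]prop-2-enoate | C=C1CCC[C@]1(C)[C@@]1(C)CC=C(C)[C@@H](OC(=O)/C=C/c2ccc(O[Si](C)(C)C(C)(C)C)c(O[Si](C)(C)C(C)(C)C)c2)C1 | intermediate
27 | (1S,5S)-2,5-dimethyl-5-[(1S)-1-methyl-2-methylidenecyclopentyl]cyclohex-2-en-1-yl (2E)-3-(3,4-dihydroxyphenyl)prop-2-enoate | C=C1CCC[C@]1(C)[C@@]1(C)CC=C(C)[C@@H](OC(=O)/C=C/c2ccc(O)c(O)c2)C1 | target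

**Count**

Total steps: 14. Longest linear sequence: 12 steps (1, 2, 3, 5, 6, 7, 8, 9, 10, 11, 13, 14).

**Steps most likely to fail**

Step 7. The alkoxide may fragment (retro-allylation) or undergo a stepwise 1,3-shift faster than the concerted shift, because both termini are fully substituted; this would lower conversion and erode the transfer of chirality. The fallback leaves the anionic manifold and sets out from 14. The alcohol is capped (TMSCl, imidazole, CH2Cl2) as trimethyl{[(2S,3E)-4-methyl-1-(2-methylcyclopent-1-en-1-yl)hepta-3,6-dien-2-yl]oxy}silane F1, so that no alkoxide exists. A neutral thermal siloxy-Cope shift (decalin, sealed tube, about 230 °C) through the same chair with the silyloxy group equatorial should give trimethyl{[(1E,3S)-3-methyl-3-[(1S)-1-methyl-2-methylidenecyclopentyl]hexa-1,5-dien-1-yl]oxy}silane F2. Methanolysis (K2CO3 cat., MeOH, 0 °C) returns to the route at 17.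

Step 11. The bias of the ring (an axial C5 methyl 1,3 to the carbonyl is expected to hinder one face) may oppose the catalyst, giving poor facial selectivity. The fallback sets out from 21 and uses the ring bias instead. Reduction with (S)-Me-CBS and catecholborane is expected to give the epimer (1R,5S)-2,5-dimethyl-5-[(1S)-1-methyl-2-methylidenecyclopentyl]cyclohex-2-en-1-ol F3. A Mitsunobu esterification with 25 (PPh3, DIAD, toluene, 0 °C → rt) should then invert C1 and return to the route at 26, passing by 22.

Step 5. The alkenyllithium may deprotonate the doubly activated methylene of the amide instead of adding, and base may move the ring alkene into conjugation. The fallback avoids a basic nucleophile and sets out from 6. DIBAL-H (CH2Cl2, −78 °C) should give 2-(2-methylcyclopent-1-en-1-yl)acetaldehyde F4. A Nozaki–Hiyama–Kishi coupling with 11 (CrCl2, NiCl2 cat., DMF, rt) should give racemic (3E)-4-methyl-1-(2-methylcyclopent-1-en-1-yl)hepta-3,6-dien-2-ol F5 with the alkene geometry retained. Dess–Martin oxidation returns to the route at 13.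

**Further compounds**

F1 | step 7 | trimethyl{[(2S,3E)-4-methyl-1-(2-methylcyclopent-1-en-1-yl)hepta-3,6-dien-2-yl]oxy}silane | CC1=C(C[C@H](O[Si](C)(C)C)/C=C(\C)CC=C)CCC1
F2 | step 7 | trimethyl{[(1E,3S)-3-methyl-3-[(1S)-1-methyl-2-methylidenecyclopentyl]hexa-1,5-dien-1-yl]oxy}silane | C=C1CCC[C@]1(C)[C@@](C)(CC=C)/C=C/O[Si](C)(C)C
F3 | step 11 | (1R,5S)-2,5-dimethyl-5-[(1S)-1-methyl-2-methylidenecyclopentyl]cyclohex-2-en-1-ol | C=C1CCC[C@]1(C)[C@@]1(C)CC=C(C)[C@H](O)C1
F4 | step 5 | 2-(2-methylcyclopent-1-en-1-yl)acetaldehyde | CC1=C(CC=O)CCC1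
F5 | step 5 | (3E)-4-methyl-1-(2-methylcyclopent-1-en-1-yl)hepta-3,6-dien-2-ol (racemic) | CC1=C(CC(O)/C=C(\C)CC=C)CCC1
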